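**Retrosynthetic overview**

1. Last disconnection: the sp2–sp3 bond between the vinylic CH that ends the (4E,6E)-2-methyl-diene and the CH2 of the two-carbon arm on C4 of ring B (the 2,4-disubstituted furan). Forward, this is a Negishi alkyl–alkenyl coupling of two finished halves: a vinyl iodide that already carries ring C (the butenolide), the S stereocentre and the diene, and the primary alkylzinc iodide of the bis-furan (rings A and B).
2. Enabling feature: the arm on ring B is an unbranched CH2–CH2 whose far carbon has only an aromatic furan carbon (C4 of ring B) in the β-position, so it can be held as a stable primary alkylzinc. Its partner is the single iodine-bearing sp2 CH of the diene, and a neutral organozinc is the nucleophile that ring C (an E enol lactone next to a vinylogously acidic CH(CH3)) tolerates.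
3. Right half: rings A and B are bought as furans and joined at the CH2 bridge (furan-3-yllithium plus 4-bromofuran-2-carbaldehyde, then ionic deoxygenation); the C4–Br of ring B becomes vinyl, then CH2CH2OH, then CH2CH2I.
4. Left half: the stereocentre comes from (R)-3-bromo-2-methylpropan-1-ol; its alkylzinc is coupled with an (E)-chloroenyne, and the alkyne is methylaluminated and iodinated to the (E,E)-iododiene.
5. Ring C is attached last in that half: 3-methylfuran-2(5H)-one, as its silyloxyfuran, adds to the α-methyl aldehyde (vinylogous aldol), and anti-elimination of the unlike adduct sets the E exocyclic double bond. No ring is built de novo.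

Key step: step 16

Remark: the exocyclic double bond of ring C is taken as drawn, E (side chain cis to the ring CH, trans to the ring oxygen), the less stable geometry of a γ-alkylidene butenolide; it is therefore set by a stereospecific elimination and kept away from base afterwards.

**Route**

Step 1
Reactants: 1 4-bromofuran-2-carbaldehyde; 2 3-bromofuran
Product: 4 racemic (4-bromofuran-2-yl)(furan-3-yl)methanol, via furan-3-yllithium 3 (not isolated)
Conditions: 2, n-BuLi, THF, −78 °C; then 1, −78 °C; H2O
Reagents that add atoms: none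
Why: Bromine–lithium exchange gives furan-3-yllithium, which keeps its position at −78 °C and adds to the aldehyde (organolithium 1,2-addition) faster than it can exchange with the C4–Br bond of ring B; the carbinol centre is formed racemic and is removed in step 2.

Step 2
Reactants: 4 racemic (4-bromofuran-2-yl)(furan-3-yl)methanol
Product: 5 4-bromo-2-(furan-3-ylmethyl)furan
Conditions: Et3SiH, CF3CO2H, CH2Cl2, −40 to 0 °C
Reagents that add atoms: none
Why: Ionic hydrogenation: CF3CO2H ionises the carbinol to a cation stabilised by both furans and Et3SiH reduces it by hydride transfer, which removes the only stereocentre and leaves the C–Br bond for step 3.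

Step 3
Reactants: 5 4-bromo-2-(furan-3-ylmethyl)furan
Product: 6 4-ethenyl-2-(furan-3-ylmethyl)furan
Conditions: vinylboronic acid pinacol ester, PdCl2(dppf) (cat.), K2CO3, 1,4-dioxane/H2O, 80 °C
Reagents that add atoms: vinylboronic acid pinacol ester, C=CB1OC(C)(C)C(C)(C)O1
Why: Suzuki–Miyaura coupling at the only C–Br bond installs the vinyl group on C4 of ring B under mild carbonate conditions that the furans tolerate.

Step 4
Reactants: 6 4-ethenyl-2-(furan-3-ylmethyl)furan
Product: 8 2-[5-(furan-3-ylmethyl)furan-3-yl]ethan-1-ol, via B-alkyl-9-BBN adduct 7 (not isolated)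
Conditions: 9-BBN, THF, 0 to 23 °C; then NaOH, H2O2, H2O, 0 °C
Reagents that add atoms: hydrogen peroxide, OO
Why: Hydroboration–oxidation: 9-BBN adds to the monosubstituted vinyl group much faster than to the aromatic furans and puts boron on the terminal carbon, and alkaline H2O2 replaces boron by OH to give the primary alcohol.

Step 5
Reactants: 8 2-[5-(furan-3-ylmethyl)furan-3-yl]ethan-1-ol
Product: 9 2-(furan-3-ylmethyl)-4-(2-iodoethyl)furan
Conditions: I2, PPh3, imidazole, CH2Cl2, 0 °C
Reagents that add atoms: iodine, II
Why: Appel-type iodination: the alkoxyphosphonium formed from PPh3/I2 is displaced by iodide in an SN2 reaction under imidazole-buffered, non-acidic conditions that spare both furans.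

Step 6
Reactants: 10 (E)-1,2-dichloroethene; 11 ethynyltrimethylsilane
Product: 12 (E)-(4-chlorobut-3-en-1-yn-1-yl)trimethylsilane
Conditions: Pd(PPh3)4 (cat.), CuI (cat.), n-BuNH2, Et2O, 23 °C, 10 in excess
Reagents that add atoms: none
Why: Sonogashira coupling of the terminal alkyne with one C–Cl bond of the excess dichloroethene proceeds with retention, so the E geometry of the later disubstituted double bond of the diene is bought in.

Step 7
Reactants: 13 (R)-3-bromo-2-methylpropan-1-ol
Product: 14 (R)-(3-bromo-2-methylpropoxy)(tert-butyl)dimethylsilane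
Conditions: t-BuMe2SiCl, imidazole, CH2Cl2, 0 to 23 °C
Reagents that add atoms: tert-butyldimethylsilyl chloride, CC(C)(C)[Si](C)(C)Cl
Why: Imidazole-mediated silylation of the primary alcohol protects it for the organometallic steps and does not touch the stereocentre.

Step 8
Reactants: 14 (R)-(3-bromo-2-methylpropoxy)(tert-butyl)dimethylsilane; 12 (E)-(4-chlorobut-3-en-1-yn-1-yl)trimethylsilane
Product: 16 tert-butyldimethyl{[(2S,4E)-2-methyl-7-(trimethylsilyl)hept-4-en-6-yn-1-yl]oxy}silane, via alkylzinc bromide 15 (not isolated)
Conditions: Zn dust, LiCl, THF, 50 °C; then 12, PdCl2(dppf) (cat.), THF, 50 °C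
Reagents that add atoms: none
Why: LiCl-assisted insertion of zinc into the primary C–Br bond gives an alkylzinc whose stereocentre, one carbon away from the metal, is not at risk, and Negishi coupling with the alkyne-activated vinyl chloride forms the sp3–sp2 bond with retention of the E geometry.

Step 9
Reactants: 16 tert-butyldimethyl{[(2S,4E)-2-methyl-7-(trimethylsilyl)hept-4-en-6-yn-1-yl]oxy}silane
Product: 17 tert-butyldimethyl{[(2S,4E)-2-methylhept-4-en-6-yn-1-yl]oxy}silane
Conditions: K2CO3 (cat.), MeOH, 23 °C
Reagents that add atoms: none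
Why: Base-catalysed methanolysis cleaves the alkynyl C–Si bond (protodesilylation) much faster than the primary tert-butyldimethylsilyl ether.

Step 10
Reactants: 17 tert-butyldimethyl{[(2S,4E)-2-methylhept-4-en-6-yn-1-yl]oxy}silane
Product: 19 tert-butyl{[(2S,4E,6E)-7-iodo-2,6-dimethylhepta-4,6-dien-1-yl]oxy}dimethylsilane, via dimethylalkenylalane 18 (not isolated)
Conditions: Me3Al, Cp2ZrCl2 (cat.), CH2Cl2, 0 to 23 °C; then I2, THF, −30 to 0 °C
Reagents that add atoms: trimethylaluminium, C[Al](C)C; iodine, II
Why: Zirconium-catalysed carboalumination adds CH3 and Al syn across the terminal alkyne with Al on the terminal carbon, and iodinolysis of the C–Al bond with retention gives the E trisubstituted vinyl iodide while the existing E double bond is untouched.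

Step 11
Reactants: 19 tert-butyl{[(2S,4E,6E)-7-iodo-2,6-dimethylhepta-4,6-dien-1-yl]oxy}dimethylsilane
Product: 20 (2S,4E,6E)-7-iodo-2,6-dimethylhepta-4,6-dien-1-ol
Conditions: Bu4NF, THF, 0 °C
Reagents that add atoms: none
Why: Fluoride-induced cleavage of the silyl ether (Si–F bond formation) frees the primary alcohol without affecting the vinyl iodide or the diene.

Step 12
Reactants: 20 (2S,4E,6E)-7-iodo-2,6-dimethylhepta-4,6-dien-1-ol
Product: 21 (2S,4E,6E)-7-iodo-2,6-dimethylhepta-4,6-dienal
Conditions: Dess–Martin periodinane, pyridine, CH2Cl2, 0 to 23 °C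
Reagents that add atoms: none
Why: Dess–Martin oxidation under pyridine buffering gives the α-methyl aldehyde without acid or strong base, so the α-stereocentre should not epimerise if the aldehyde is used at once.

Step 13
Reactants: 22 3-methylfuran-2(5H)-one
Product: 23 trimethyl[(3-methylfuran-2-yl)oxy]silane
Conditions: Me3SiOTf, Et3N, Et2O, 0 °C
Reagents that add atoms: trimethylsilyl trifluoromethanesulfonate, C[Si](C)(C)OS(=O)(=O)C(F)(F)F
Why: Soft enolisation and O-silylation of the butenolide gives the aromatic 2-silyloxyfuran, the nucleophilic form of ring C.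

Step 14
Reactants: 21 (2S,4E,6E)-7-iodo-2,6-dimethylhepta-4,6-dienal; 23 trimethyl[(3-methylfuran-2-yl)oxy]silane
Product: 25 (5S)-5-[(1R,2S,4E,6E)-1-hydroxy-7-iodo-2,6-dimethylhepta-4,6-dien-1-yl]-3-methylfuran-2(5H)-one, via trimethylsilyl ether 24 (not isolated)
Conditions: Bu4NF (cat.), THF, −78 °C; then 1 M HCl, 0 °C
Reagents that add atoms: none
Why: Fluoride-catalysed vinylogous Mukaiyama aldol addition: the ammonium dienolate released from 23 attacks the aldehyde through C5 of the furan in an open, extended transition state that should favour the unlike (erythro) relation between the new ring stereocentre (5S) and the carbinol carbon (1R), the latter set by 1,2-induction from the α-methyl centre (attack anti to its CH2 chain), while silyl transfer to the aldolate (24) blocks retro-aldol until acidic work-up frees the alcohol.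

Step 15
Reactants: 25 (5S)-5-[(1R,2S,4E,6E)-1-hydroxy-7-iodo-2,6-dimethylhepta-4,6-dien-1-yl]-3-methylfuran-2(5H)-one
Product: 26 (5E)-5-[(2S,4E,6E)-7-iodo-2,6-dimethylhepta-4,6-dien-1-ylidene]-3-methylfuran-2(5H)-one
Conditions: PPh3, diethyl azodicarboxylate, THF, −30 to 23 °C
Reagents that add atoms: none
Why: Mitsunobu-type dehydration: the alkoxyphosphonium group leaves antiperiplanar to the acidic ring hydrogen at C5 (E2 anti-elimination), so the unlike adduct should give only the E exocyclic double bond (side chain cis to the ring CH), and both stereocentres made in step 14 are erased.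

Step 16
Reactants: 26 (5E)-5-[(2S,4E,6E)-7-iodo-2,6-dimethylhepta-4,6-dien-1-ylidene]-3-methylfuran-2(5H)-one; 9 2-(furan-3-ylmethyl)-4-(2-iodoethyl)furan
Product: 28 (5E)-5-{(2S,4E,6E)-9-[5-(furan-3-ylmethyl)furan-3-yl]-2,6-dimethylnona-4,6-dien-1-ylidene}-3-methylfuran-2(5H)-one (target), via alkylzinc iodide 27 (not isolated)
Conditions: 9, Zn dust, LiCl, THF, 23 °C; then 26, PdCl2(dppf) (cat.), THF, 23 °C, dark
Reagents that add atoms: none
Why: Zerovalent palladium inserts into the C(sp2)–I bond at the diene terminus of 26 with retention, the primary alkyl group of 27 is transferred from zinc, and reductive elimination (favoured over β-hydride elimination by the wide bite angle of dppf) forms the sp2–sp3 bond, a Negishi alkyl–alkenyl cross-coupling. The closest known reaction type is the coupling of primary alkylzinc halides with (E)-2-methyl-1-iodoalkenes, and organozinc cross-couplings are known on halides that already carry a γ-alkylidene butenolide. No ring is closed and no stereocentre is created; the step has to preserve three alkene geometries (both E double bonds of the diene and the kinetically set E enol-lactone double bond of ring C) and the S stereocentre, whose hydrogen is vinylogously acidic. This is secured by the neutral, base-free and weakly nucleophilic organozinc, which neither deprotonates that position nor adds to the lactone carbonyl, whereas the basic borate conditions of a B-alkyl coupling would endanger both. Chemoselectivity rests on the C–I bond being the only site of oxidative addition (the enol ester C–O bond and the furans are inert), so that in one operation two finished halves, with all rings and all stereochemistry in place and no protecting group, become the target.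

**Compound list**

1 | 4-bromofuran-2-carbaldehyde | O=Cc1cc(Br)co1 | starting material
2 | 3-bromofuran | Brc1ccoc1 | starting material
3 | furan-3-yllithium | [Li]c1ccoc1 | intermediate
4 | racemic (4-bromofuran-2-yl)(furan-3-yl)methanol | OC(c1cc(Br)co1)c1ccoc1 | intermediate
5 | 4-bromo-2-(furan-3-ylmethyl)furan | Brc1coc(Cc2ccoc2)c1 | intermediate
6 | 4-ethenyl-2-(furan-3-ylmethyl)furan | C=Cc1coc(Cc2ccoc2)c1 | intermediate
7 | 9-{2-[5-(furan-3-ylmethyl)furan-3-yl]ethyl}-9-borabicyclo[3.3.1]nonane | C(Cc1coc(Cc2ccoc2)c1)B1C2CCCC1CCC2 | intermediate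
8 | 2-[5-(furan-3-ylmethyl)furan-3-yl]ethan-1-ol | OCCc1coc(Cc2ccoc2)c1 | intermediate
9 | 2-(furan-3-ylmethyl)-4-(2-iodoethyl)furan | ICCc1coc(Cc2ccoc2)c1 | intermediate
10 | (E)-1,2-dichloroethene | Cl/C=C/Cl | starting material
11 | ethynyltrimethylsilane | C#C[Si](C)(C)C | starting material
12 | (E)-(4-chlorobut-3-en-1-yn-1-yl)trimethylsilane | C[Si](C)(C)C#C/C=C/Cl | intermediate
13 | (R)-3-bromo-2-methylpropan-1-ol | OC[C@@H](C)CBr | starting material
14 | (R)-(3-bromo-2-methylpropoxy)(tert-butyl)dimethylsilane | CC(C)(C)[Si](C)(C)OC[C@@H](C)CBr | intermediate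
15 | {(R)-3-[(tert-butyldimethylsilyl)oxy]-2-methylpropyl}zinc bromide | CC(C)(C)[Si](C)(C)OC[C@@H](C)C[Zn]Br | intermediate
16 | tert-butyldimethyl{[(2S,4E)-2-methyl-7-(trimethylsilyl)hept-4-en-6-yn-1-yl]oxy}silane | CC(C)(C)[Si](C)(C)OC[C@@H](C)C/C=C/C#C[Si](C)(C)C | intermediate
17 | tert-butyldimethyl{[(2S,4E)-2-methylhept-4-en-6-yn-1-yl]oxy}silane | CC(C)(C)[Si](C)(C)OC[C@@H](C)C/C=C/C#C | intermediate
18 | {(1E,3E,6S)-7-[(tert-butyldimethylsilyl)oxy]-2,6-dimethylhepta-1,3-dien-1-yl}dimethylaluminium | CC(C)(C)[Si](C)(C)OC[C@@H](C)C/C=C/C(C)=C/[Al](C)C | intermediate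
19 | tert-butyl{[(2S,4E,6E)-7-iodo-2,6-dimethylhepta-4,6-dien-1-yl]oxy}dimethylsilane | CC(C)(C)[Si](C)(C)OC[C@@H](C)C/C=C/C(C)=C/I | intermediate
20 | (2S,4E,6E)-7-iodo-2,6-dimethylhepta-4,6-dien-1-ol | OC[C@@H](C)C/C=C/C(C)=C/I | intermediate
21 | (2S,4E,6E)-7-iodo-2,6-dimethylhepta-4,6-dienal | O=C[C@@H](C)C/C=C/C(C)=C/I | intermediate
22 | 3-methylfuran-2(5H)-one | CC1=CCOC1=O | starting material
23 | trimethyl[(3-methylfuran-2-yl)oxy]silane | Cc1ccoc1O[Si](C)(C)C | intermediate
24 | (5S)-5-{(1R,2S,4E,6E)-7-iodo-2,6-dimethyl-1-[(trimethylsilyl)oxy]hepta-4,6-dien-1-yl}-3-methylfuran-2(5H)-one | CC1=C[C@@H]([C@H](O[Si](C)(C)C)[C@@H](C)C/C=C/C(C)=C/I)OC1=O | intermediate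
25 | (5S)-5-[(1R,2S,4E,6E)-1-hydroxy-7-iodo-2,6-dimethylhepta-4,6-dien-1-yl]-3-methylfuran-2(5H)-one | CC1=C[C@@H]([C@H](O)[C@@H](C)C/C=C/C(C)=C/I)OC1=O | intermediate
26 | (5E)-5-[(2S,4E,6E)-7-iodo-2,6-dimethylhepta-4,6-dien-1-ylidene]-3-methylfuran-2(5H)-one | CC1=C/C(=C\[C@@H](C)C/C=C/C(C)=C/I)OC1=O | intermediate
27 | {2-[5-(furan-3-ylmethyl)furan-3-yl]ethyl}zinc iodide | I[Zn]CCc1coc(Cc2ccoc2)c1 | intermediate
28 | (5E)-5-{(2S,4E,6E)-9-[5-(furan-3-ylmethyl)furan-3-yl]-2,6-dimethylnona-4,6-dien-1-ylidene}-3-methylfuran-2(5H)-one | CC1=C/C(=C\[C@@H](C)C/C=C/C(C)=C/CCc2coc(Cc3ccoc3)c2)OC1=O | target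

**Step count and risks**

Total steps: 16 (steps 6 and 13 prepare the small partners 12 and 23).
Longest linear sequence: 9 steps, from 13 to 28 (steps 7–12 and 14–16).

Steps most likely to fail:

1. Step 16 (key step). What may go wrong: slow transmetalation with competing β-hydride elimination or protodezincation, or geometric isomerisation of the exocyclic enol-lactone double bond and epimerisation at the neighbouring CH(CH3) under palladium or Lewis-acidic zinc salts. Fallback (the same bond is formed before ring C exists): it sets out from iodide 19 and borane 7 (made from 6 as in step 4, without the oxidation). A B-alkyl Suzuki–Miyaura coupling (PdCl2(dppf), AsPh3, Cs2CO3, DMF/THF/H2O, 23 °C) should give the coupled tert-butyldimethylsilyl ether F1; Bu4NF should give the dienol F2; Dess–Martin periodinane should give the dienal F3; fluoride-catalysed vinylogous aldol addition of 23 should give the trimethylsilyl ether F4 and, after acidic work-up, the unlike hydroxy butenolide F5; PPh3/diethyl azodicarboxylate anti-elimination then makes the E double bond of ring C in the last operation, and the sequence comes back to the route at 28.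

2. Step 14. What may go wrong: low unlike/like selectivity of the open transition state, or epimerisation of the α-methyl aldehyde by the basic ammonium dienolate. Fallback (other diastereomer, other elimination mechanism): it sets out from 21 and 23. With BF3·OEt2 (CH2Cl2, −78 °C) the Lewis acid-promoted vinylogous Mukaiyama aldol addition is non-basic and should favour the like hydroxy butenolide F6. F6 is treated with methyl N-(triethylammoniosulfonyl)carbamate (Burgess reagent, benzene, 50 °C) to give the sulfamate salt F7, whose thermal syn-elimination toward the acidic ring hydrogen should give the same E-alkylidene butenolide; the sequence comes back at 26.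

3. Step 2. What may go wrong: acid-induced oligomerisation (attack of a furan on the furfuryl cation) or ring opening outrunning the hydride transfer. Fallback (basic instead of cationic reduction): it sets out from 4. Oxidation with MnO2 (CH2Cl2, 23 °C) should give the ketone F8, and Wolff–Kishner reduction (N2H4·H2O, KOH, diethylene glycol, 120 then 190 °C) through the hydrazone F9 should give the methylene compound; the sequence comes back at 5.

**Further compounds**

F1 | step 16 | tert-butyl{[(2S,4E,6E)-9-[5-(furan-3-ylmethyl)furan-3-yl]-2,6-dimethylnona-4,6-dien-1-yl]oxy}dimethylsilane | CC(C)(C)[Si](C)(C)OC[C@@H](C)C/C=C/C(C)=C/CCc1coc(Cc2ccoc2)c1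
F2 | step 16 | (2S,4E,6E)-9-[5-(furan-3-ylmethyl)furan-3-yl]-2,6-dimethylnona-4,6-dien-1-ol | OC[C@@H](C)C/C=C/C(C)=C/CCc1coc(Cc2ccoc2)c1
F3 | step 16 | (2S,4E,6E)-9-[5-(furan-3-ylmethyl)furan-3-yl]-2,6-dimethylnona-4,6-dienal | O=C[C@@H](C)C/C=C/C(C)=C/CCc1coc(Cc2ccoc2)c1
F4 | step 16 | (5S)-5-{(1R,2S,4E,6E)-9-[5-(furan-3-ylmethyl)furan-3-yl]-2,6-dimethyl-1-[(trimethylsilyl)oxy]nona-4,6-dien-1-yl}-3-methylfuran-2(5H)-one | CC1=C[C@@H]([C@H](O[Si](C)(C)C)[C@@H](C)C/C=C/C(C)=C/CCc2coc(Cc3ccoc3)c2)OC1=O
F5 | step 16 | (5S)-5-{(1R,2S,4E,6E)-9-[5-(furan-3-ylmethyl)furan-3-yl]-1-hydroxy-2,6-dimethylnona-4,6-dien-1-yl}-3-methylfuran-2(5H)-one | CC1=C[C@@H]([C@H](O)[C@@H](C)C/C=C/C(C)=C/CCc2coc(Cc3ccoc3)c2)OC1=O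
F6 | step 14 | (5R)-5-[(1R,2S,4E,6E)-1-hydroxy-7-iodo-2,6-dimethylhepta-4,6-dien-1-yl]-3-methylfuran-2(5H)-one | CC1=C[C@H]([C@H](O)[C@@H](C)C/C=C/C(C)=C/I)OC1=O
F7 | step 14 | triethylammonium salt of the N-(methoxycarbonyl)sulfamate ester of F6 | CC1=C[C@H]([C@H](OS(=O)(=O)[N-]C(=O)OC)[C@@H](C)C/C=C/C(C)=C/I)OC1=O.CC[NH+](CC)CC
F8 | step 2 | (4-bromofuran-2-yl)(furan-3-yl)methanone | O=C(c1cc(Br)co1)c1ccoc1
F9 | step 2 | [(4-bromofuran-2-yl)(furan-3-yl)methylidene]hydrazine | NN=C(c1cc(Br)co1)c1ccoc1
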